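**Plan**

- Retrosynthesis: the interflavanyl C4–C6 bond is cut first, which leaves two copies of one monomer, (2S,3S)-3',4'-di-O-benzyl-ent-epifisetinidol 13. Its C3 carbinol goes back to racemic flavan-3-one 11, and the C2–C3 bond of ring C is cut to open-chain nitrostyrene 7 (ring A salicylaldehyde, nitromethane, ring B benzyl alcohol).
- Enabling feature: C2–H sits on O1 and is benzylic to the 3,4-dioxygenated ring B (a hydride donor), C4 is a methylene, and C2 and C4 are 1,5-related through O1–C8a–C4a. A 1,5-hydride shift C2→C4 followed by C3→C2 bonding therefore closes ring C with no external redox reagent.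
- Forward order: ring A aldehyde → O1 ether to the ring B benzyl unit → nitroalkene → ring C by C2–C3 closure (nitro as helper, removed by Nef) → 3-ketone → cis-alcohol → free 7-phenol → C4 activation through the ring A para-quinone methide (O7 is para to C4a) → C4–C6 coupling → debenzylation.
- Stereochemistry: one transfer hydrogenation with RuCl(p-cymene)[(S,S)-TsDPEN] under dynamic kinetic resolution fixes C3 and funnels the labile C2 to cis. The monomer is used twice (four stereocentres), and upper C4 follows from attack anti to the 3-OH of the 2,3-cis electrophile.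

Key step: step 4

Remark: RuCl(p-cymene)[(S,S)-TsDPEN] is taken to deliver hydride to the Re face of C3 of ketone 11; should the sense be the reverse, the (R,R) complex is used with no other change.

**Route**

Step 1
Reactants: 1 2,4-dihydroxybenzaldehyde
Product: 2 4-formyl-3-hydroxyphenyl pivalate
Conditions: PivCl (1.05 equiv), Et3N, CH2Cl2, −20 → 0 °C
Reagents that add atoms: pivaloyl chloride, CC(C)(C)C(Cl)=O
Why: Regioselective O-acylation, since the 2-OH is held in a hydrogen bond to the formyl group while the 4-OH is the more acidic and accessible phenol, so one equivalent of acid chloride should esterify O4 only.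

Step 2
Reactants: 2 4-formyl-3-hydroxyphenyl pivalate; 3 3,4-bis(benzyloxy)benzyl alcohol
Product: 4 3-{[3,4-bis(benzyloxy)phenyl]methoxy}-4-formylphenyl pivalate
Conditions: PPh3, DIAD, THF, 0 °C → rt
Reagents that add atoms: none
Why: Mitsunobu etherification, in which the acidic salicylaldehyde-type phenol displaces the activated primary benzylic alcohol under neutral conditions that leave the pivalate untouched.

Step 3
Reactants: 4 3-{[3,4-bis(benzyloxy)phenyl]methoxy}-4-formylphenyl pivalate; 5 nitromethane
Product: 7 3-{[3,4-bis(benzyloxy)phenyl]methoxy}-4-[(E)-2-nitroethenyl]phenyl pivalate, via nitroaldol adduct 6 (not isolated)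
Conditions: MeNO2 (solvent), Et3N (cat.), rt; then MsCl, Et3N, CH2Cl2, 0 °C
Reagents that add atoms: none
Why: Henry (nitroaldol) reaction followed by mesylation and E1cB elimination, which should give the conjugated nitroalkene in its thermodynamically preferred E geometry under conditions mild enough for the aryl pivalate.

Step 4
Reactants: 7 3-{[3,4-bis(benzyloxy)phenyl]methoxy}-4-[(E)-2-nitroethenyl]phenyl pivalate
Product: 9 2-[3,4-bis(benzyloxy)phenyl]-3-nitrochroman-7-yl pivalate (racemic), via oxocarbenium nitronate zwitterion 8 (not isolated)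
Conditions: Sc(OTf)3 (10 mol %), ClCH2CH2Cl (0.02 M), 4 Å MS, 60 °C
Reagents that add atoms: none
Why: Proposed new method: Sc(OTf)3 on the nitro group lowers the LUMO of the nitroalkene, and a through-space suprafacial 1,5-hydride shift from the O1–CH2 carbon (the future C2, a hydride donor because the resulting aryloxocarbenium ion is stabilised by the para-benzyloxy group of ring B) to the benzylic alkene carbon C4 gives zwitterion 8, whose nitronate carbon C3 then adds to the oxocarbenium carbon C2 in a Henry/Mannich-type step. The closest known reaction type is the Lewis-acid-catalysed hydride shift/ring closure (internal redox of the tert-amino-effect type) of 2-(benzyloxy)benzylidene malonates and barbiturates to 2-arylchromans; what is new is the nitroalkene as acceptor, which is intrinsically more electrophilic than an alkylidene malonate and leaves a nitro group that step 5 turns into the C3 carbonyl. Ring C closes in the 6-endo-trig mode with respect to the O1=C2 oxocarbenium bond, the C3=N bond of the nitronate being exocyclic. C2 and C3 arise as a racemate, with 2,3-trans expected to prevail under thermodynamic control because C3 is epimerisable next to the nitro group, and this is of no consequence since C3 becomes trigonal and C2 labile in step 5 and both are set in step 6. The selectivity needed is hydride transfer ahead of Friedel–Crafts attack of ring B on the activated nitroalkene and ahead of bimolecular reactions: only the ortho OCH2 group can reach C4 through a six-membered transition state, high dilution disfavours bimolecular paths, and the 7-O-pivalate, unlike an ether, does not feed electron density into the nitroalkene.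

Step 5
Reactants: 9 2-[3,4-bis(benzyloxy)phenyl]-3-nitrochroman-7-yl pivalate
Product: 11 2-[3,4-bis(benzyloxy)phenyl]-3-oxochroman-7-yl pivalate (racemic), via potassium nitronate 10 (not isolated)
Conditions: KOtBu, THF, −78 °C; then dimethyldioxirane in acetone, −78 → 0 °C
Reagents that add atoms: dimethyldioxirane, CC1(C)OO1
Why: Oxidative Nef reaction, in which the C3 nitronate is cleaved at its C=N bond by electrophilic oxygen transfer at low temperature, before retro-oxa-Michael opening of ring C or loss of the pivalate can compete.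

Step 6
Reactants: 11 2-[3,4-bis(benzyloxy)phenyl]-3-oxochroman-7-yl pivalate
Product: 12 (2S,3S)-2-[3,4-bis(benzyloxy)phenyl]-3-hydroxychroman-7-yl pivalate
Conditions: RuCl(p-cymene)[(S,S)-TsDPEN] (2 mol %), HCO2H/Et3N (5:2), EtOAc, 35 °C, argon
Reagents that add atoms: none
Why: Noyori asymmetric transfer hydrogenation with dynamic kinetic resolution, in which C2–H (alpha to the ketone, benzylic and alpha to aryloxy) should epimerise under Et3N faster than the ketone is reduced, the chiral ruthenium hydride sets C3 as S by Re-face delivery, and the C2 epimer whose aryl group is anti to the incoming hydride reacts faster, which gives the 2,3-cis (2S,3S) alcohol.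

Step 7
Reactants: 12 (2S,3S)-2-[3,4-bis(benzyloxy)phenyl]-3-hydroxychroman-7-yl pivalate
Product: 13 (2S,3S)-2-[3,4-bis(benzyloxy)phenyl]chroman-3,7-diol (3',4'-di-O-benzyl-ent-epifisetinidol)
Conditions: K2CO3 (1.5 equiv), MeOH/THF, rt
Reagents that add atoms: none
Why: Base-mediated methanolysis (transesterification) of the aryl pivalate, which cannot epimerise C2 because ring B is fully etherified and no quinone methide can form there.

Step 8
Reactants: 13 (2S,3S)-2-[3,4-bis(benzyloxy)phenyl]chroman-3,7-diol
Product: 15 (2S,3S,4R)-2-[3,4-bis(benzyloxy)phenyl]-4-methoxychroman-3,7-diol (4α-methoxy; 3,4-trans), via para-quinone methide 14 (not isolated)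
Conditions: DDQ (1.0 equiv), CH2Cl2/MeOH (4:1), −20 → 0 °C
Reagents that add atoms: methanol, CO
Why: Quinone dehydrogenation of a para-alkylphenol, in which DDQ oxidises the only free phenol (O7 is para to C4a) to quinone methide 14 and methanol adds to C4 with rearomatisation, anti to the 3-OH, while the aryl ethers of ring B and C2–H should react far more slowly.

Step 9
Reactants: 15 (2S,3S,4R)-2-[3,4-bis(benzyloxy)phenyl]-4-methoxychroman-3,7-diol; 13 (2S,3S)-2-[3,4-bis(benzyloxy)phenyl]chroman-3,7-diol (4 equiv, excess recovered)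
Product: 17 3',4'-di-O-benzyl-ent-epifisetinidol-(4α→6)-3',4'-di-O-benzyl-ent-epifisetinidol, via C4 benzylic cation 16 (not isolated)
Conditions: BF3·OEt2 (0.3 equiv), THF/CH2Cl2, −20 → 0 °C
Reagents that add atoms: none
Why: Lewis-acid Friedel–Crafts alkylation of the proanthocyanidin-condensation type, in which BF3 abstracts the 4-methoxy group to give the C4 benzylic cation 16 (stabilised by the para 7-OH and the ortho O1), the resorcinol-type ring A of 13 attacks through C6 (ortho to the 7-OH, para to O1 and unhindered, whereas C8 lies between two oxygens) from the face anti to the 3-OH of the 2,3-cis electrophile, which sets upper C4 as 3,4-trans, loss of a proton returns methanol and BF3, and the excess of 13 holds back oligomerisation.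

Step 10
Reactants: 17 3',4'-di-O-benzyl-ent-epifisetinidol-(4α→6)-3',4'-di-O-benzyl-ent-epifisetinidol
Product: 18 ent-epifisetinidol-(4α→6)-ent-epifisetinidol (target)
Conditions: H2 (1 atm), Pd(OH)2/C, THF/MeOH, rt
Reagents that add atoms: none
Why: Catalytic hydrogenolysis of the four benzyl aryl ethers under neutral conditions at one atmosphere, where the cyclic benzylic C2–O1 bonds and the interflavanyl bond should survive.

**Compound list**

1 | 2,4-dihydroxybenzaldehyde | O=Cc1ccc(O)cc1O | starting material
2 | 4-formyl-3-hydroxyphenyl pivalate | CC(C)(C)C(=O)Oc1ccc(C=O)c(O)c1 | intermediate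
3 | 3,4-bis(benzyloxy)benzyl alcohol | OCc1ccc(OCc2ccccc2)c(OCc2ccccc2)c1 | starting material
4 | 3-{[3,4-bis(benzyloxy)phenyl]methoxy}-4-formylphenyl pivalate | CC(C)(C)C(=O)Oc1ccc(C=O)c(OCc2ccc(OCc3ccccc3)c(OCc3ccccc3)c2)c1 | intermediate
5 | nitromethane | C[N+](=O)[O-] | starting material
6 | 3-{[3,4-bis(benzyloxy)phenyl]methoxy}-4-(1-hydroxy-2-nitroethyl)phenyl pivalate (racemic nitroaldol adduct, formed in the flask) | CC(C)(C)C(=O)Oc1ccc(C(O)C[N+](=O)[O-])c(OCc2ccc(OCc3ccccc3)c(OCc3ccccc3)c2)c1 | intermediate
7 | 3-{[3,4-bis(benzyloxy)phenyl]methoxy}-4-[(E)-2-nitroethenyl]phenyl pivalate | CC(C)(C)C(=O)Oc1ccc(/C=C/[N+](=O)[O-])c(OCc2ccc(OCc3ccccc3)c(OCc3ccccc3)c2)c1 | intermediate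
8 | zwitterion with aryloxocarbenium ion at C2 and nitronate at C3 (formed in the flask) | CC(C)(C)C(=O)Oc1ccc(CC=[N+]([O-])[O-])c([O+]=Cc2ccc(OCc3ccccc3)c(OCc3ccccc3)c2)c1 | intermediate
9 | 2-[3,4-bis(benzyloxy)phenyl]-3-nitrochroman-7-yl pivalate (racemic, 2,3-trans expected to prevail) | CC(C)(C)C(=O)Oc1ccc2c(c1)OC(c1ccc(OCc3ccccc3)c(OCc3ccccc3)c1)C([N+](=O)[O-])C2 | intermediate
10 | potassium nitronate of 9 (formed in the flask) | CC(C)(C)C(=O)Oc1ccc2c(c1)OC(c1ccc(OCc3ccccc3)c(OCc3ccccc3)c1)C(C2)=[N+]([O-])[O-].[K+] | intermediate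
11 | 2-[3,4-bis(benzyloxy)phenyl]-3-oxochroman-7-yl pivalate (racemic flavan-3-one) | CC(C)(C)C(=O)Oc1ccc2c(c1)OC(c1ccc(OCc3ccccc3)c(OCc3ccccc3)c1)C(=O)C2 | intermediate
12 | (2S,3S)-2-[3,4-bis(benzyloxy)phenyl]-3-hydroxychroman-7-yl pivalate | CC(C)(C)C(=O)Oc1ccc2c(c1)O[C@@H](c1ccc(OCc3ccccc3)c(OCc3ccccc3)c1)[C@@H](O)C2 | intermediate
13 | (2S,3S)-2-[3,4-bis(benzyloxy)phenyl]chroman-3,7-diol | Oc1ccc2c(c1)O[C@@H](c1ccc(OCc3ccccc3)c(OCc3ccccc3)c1)[C@@H](O)C2 | intermediate
14 | (2S,3S)-2-[3,4-bis(benzyloxy)phenyl]-3-hydroxy-2,3-dihydro-7H-chromen-7-one (ring A para-quinone methide with C4=C4a, formed in the flask) | O=C1C=CC2=C[C@H](O)[C@H](c3ccc(OCc4ccccc4)c(OCc4ccccc4)c3)OC2=C1 | intermediate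
15 | (2S,3S,4R)-2-[3,4-bis(benzyloxy)phenyl]-4-methoxychroman-3,7-diol (4α-methoxy; 3,4-trans) | Oc1ccc2c(c1)O[C@@H](c1ccc(OCc3ccccc3)c(OCc3ccccc3)c1)[C@@H](O)[C@@H]2OC | intermediate
16 | (2S,3S)-2-[3,4-bis(benzyloxy)phenyl]-3,7-dihydroxychroman-4-ylium methoxytrifluoroborate (C4 benzylic cation, formed in the flask) | Oc1ccc2c(c1)O[C@@H](c1ccc(OCc3ccccc3)c(OCc3ccccc3)c1)[C@@H](O)[CH+]2.CO[B-](F)(F)F | intermediate
17 | 3',4'-di-O-benzyl-ent-epifisetinidol-(4α→6)-3',4'-di-O-benzyl-ent-epifisetinidol | Oc1ccc2c(c1)O[C@@H](c1ccc(OCc3ccccc3)c(OCc3ccccc3)c1)[C@@H](O)[C@@H]2c1cc2c(cc1O)O[C@@H](c1ccc(OCc3ccccc3)c(OCc3ccccc3)c1)[C@@H](O)C2 | intermediate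
18 | ent-epifisetinidol-(4α→6)-ent-epifisetinidol | Oc1ccc2c(c1)O[C@@H](c1ccc(O)c(O)c1)[C@@H](O)[C@@H]2c1cc2c(cc1O)O[C@@H](c1ccc(O)c(O)c1)[C@@H](O)C2 | target

**Totals**

Total steps: 10. Longest linear sequence: 10 steps (1 → 18; compound 13 enters step 9 a second time as the nucleophile, so there is no separate branch).

**Steps most likely to fail**

Step 4 (labelled step). The hydride shift may not start because the alkoxy-substituted nitroalkene is too weak an acceptor, or Friedel–Crafts alkylation by ring B and Lewis-acid cleavage of the benzylic ether may outpace it. The fallback uses known chemistry, still closes ring C at C2–C3, sets out from aldehyde 4 and returns at ketone 11. Wittig olefination of 4 with Ph3P=CHCHO gives (E)-3-(2-{[3,4-bis(benzyloxy)phenyl]methoxy}-4-(pivaloyloxy)phenyl)prop-2-enal F1. The enal, an acceptor class with precedent in Lewis-acid hydride-shift/cyclisation of ethers, is cyclised with BF3·OEt2 in CH2Cl2 to racemic 2-[3,4-bis(benzyloxy)phenyl]-3-formylchroman-7-yl pivalate F2. Copper-catalysed aerobic deformylation of this alpha-branched aldehyde (Cu(OAc)2, 2,2'-bipyridine, DABCO, O2, DMF) excises the formyl carbon and gives 11.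

Step 6. Epimerisation at C2 may be slower than reduction, or facial discrimination by the catalyst may be weak, so that trans alcohol or material of low enantiomeric purity results. The fallback sets out from 11 and returns at 13. Reduction with LiBH(s-Bu)3 (THF, −78 °C), which attacks anti to the 2-aryl group, gives the racemic 2,3-cis alcohol, that is 12 together with its (2R,3R) enantiomer F3. Esterification of the mixture with (S)-O-methylmandelic acid (DCC, DMAP) gives two diastereomeric esters, the (S)-O-methylmandelate of 12 F4 and the (S)-O-methylmandelate of F3 F5, which are separated by chromatography or crystallisation. K2CO3 in MeOH then cleaves the mandelate and the pivalate of F4 together and delivers 13.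

Step 9. Alkylation may run on beyond the dimer, attack may occur through C8 instead of C6, or the acid may re-ionise the new C4–C6 bond. The fallback sets out from 15 and returns at 17. Exchange of the 4-methoxy group with benzyl mercaptan and a trace of acid gives the 4α-benzylsulfanyl analogue of 15 F6. Thiophilic activation with AgBF4 in THF at 0 °C in the presence of 13 then forms the C4–C6 bond under neutral conditions and gives 17.

**Further compounds**

F1 | step 4 | (E)-3-(2-{[3,4-bis(benzyloxy)phenyl]methoxy}-4-(pivaloyloxy)phenyl)prop-2-enal | CC(C)(C)C(=O)Oc1ccc(/C=C/C=O)c(OCc2ccc(OCc3ccccc3)c(OCc3ccccc3)c2)c1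
F2 | step 4 | 2-[3,4-bis(benzyloxy)phenyl]-3-formylchroman-7-yl pivalate (racemic) | CC(C)(C)C(=O)Oc1ccc2c(c1)OC(c1ccc(OCc3ccccc3)c(OCc3ccccc3)c1)C(C=O)C2
F3 | step 6 | (2R,3R)-2-[3,4-bis(benzyloxy)phenyl]-3-hydroxychroman-7-yl pivalate | CC(C)(C)C(=O)Oc1ccc2c(c1)O[C@H](c1ccc(OCc3ccccc3)c(OCc3ccccc3)c1)[C@H](O)C2
F4 | step 6 | (2S,3S)-2-[3,4-bis(benzyloxy)phenyl]-7-(pivaloyloxy)chroman-3-yl (S)-2-methoxy-2-phenylacetate | CC(C)(C)C(=O)Oc1ccc2c(c1)O[C@@H](c1ccc(OCc3ccccc3)c(OCc3ccccc3)c1)[C@@H](OC(=O)[C@@H](OC)c1ccccc1)C2
F5 | step 6 | (2R,3R)-2-[3,4-bis(benzyloxy)phenyl]-7-(pivaloyloxy)chroman-3-yl (S)-2-methoxy-2-phenylacetate | CC(C)(C)C(=O)Oc1ccc2c(c1)O[C@H](c1ccc(OCc3ccccc3)c(OCc3ccccc3)c1)[C@H](OC(=O)[C@@H](OC)c1ccccc1)C2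
F6 | step 9 | (2S,3R,4R)-2-[3,4-bis(benzyloxy)phenyl]-4-(benzylsulfanyl)chroman-3,7-diol (4α-benzylsulfanyl; 2,3-cis; 3,4-trans) | Oc1ccc2c(c1)O[C@@H](c1ccc(OCc3ccccc3)c(OCc3ccccc3)c1)[C@@H](O)[C@@H]2SCc1ccccc1
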